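Red puts 74.9% of its free monomer into chains by 6.00 min, more than the 11.2% of green at that time, and the two recipes differ in their initiator.

| flask | free monomer | protic impurity | initiator | stray impurity | remark | time |
|---|---|---|---|---|---|---|
| green | 0.10 M | 5 mM | 2.5 mM | 4.9 mM | run made earlier |  |
| red | 0.10 M | 5 mM | 10 mM | 4.9 mM | run made earlier |  |
| south-east | 0.10 M | 5.00 mM | 5.0 mM | 4.9 mM |  | 10 min |
| north | 0.10 M | 5.00 mM | 5.0 mM | 4.9 mM |  | 15 min |

| green: time / min | green: monomer in chains / % | red: time / min | red: monomer in chains / % |
|---|---|---|---|
| 0.500 | 0 | 0.417 | 1.9 |
| 0.833 | 0 | 1.33 | 13.9 |
| 1.33 | 2.0 | 2.00 | 22.0 |
| 2.00 | 3.2 | 3.00 | 40.3 |
| 4.00 | 6.0 | 5.00 | 65.4 |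
| 6.00 | 11.2 | 6.00 | 74.9 |

(standard deviation of a reading: 1 percentage point)

- the average divides the monomer in chains by the number of chains begun, living and dead together
- what was read earlier has a scatter of 1 percentage point, one standard deviation
- what may be going on: free monomer + initiator -> living end + monomer in chains; free monomer + living end -> monomer in chains + living end; protic impurity + free monomer -> quenched substrate; initiator + stray impurity -> spent initiator
- the earlier runs do not show the number of chains; that part of a forecast is a guess

* which of the two ends with the longer chains by the average number of monomer units in a chain (chains begun, living or dead) ("neither" if they lie within 10%) (south-east / north / neither)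
* average number of monomer units in a chain (chains begun, living or dead) at the end, south-east
* average number of monomer units in a chain (chains begun, living or dead) at the end, north

I build the flask up one process at a time. With propagation and a fixed number of living ends, free monomer falls exponentially (pseudo-first-order), with a slope proportional to the ends. The average length is monomer in chains divided by chains begun, so if the chain count stands still, it cancels from the ratio of lengths at two times. That ratio is one minus the exponential of minus slope times time, taken at the later time and divided by the same at the earlier time.

Adding the protic impurity takes 5.00% of the charge out of reach, the same factor at both times, so the ratio stays as it was. With that taken off, green's readings from 2.00 min to 6.00 min give a slope of 0.0228 /min, a reading with its scatter.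

Adding the loss of initiator to stray impurity takes initiator away from the births of ends. In south-east and north, initiator tops stray impurity by 0.100% of the monomer charge, and I assume that the count of ends stops growing well before 10 min; that is an assumption and not a reading. The earlier runs do not show the count, so I guess 3 times green's ends, which gives a slope of 0.0684 /min. The ratio for north over south-east is then 1.30, and this is the stretch, the growth of length at a frozen chain count. A guess of 2 gives 1.35. Both lie more than 10% above 1, so I commit to north and to no absolute length.

The forecast says north, with 42 for south-east and 57 for north, a ratio of 1.36, and it warns: “The chain count is inferred, not measured.”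

The flask gives north, with 77.1 for south-east and 102 for north.

    free monomer + initiator → living end + monomer in chains (k = 0.0420 /M/s)
    free monomer + living end → monomer in chains + living end, rate k2*[living end]*[free monomer] (k = 2.00 /M/s)
    protic impurity + free monomer → quenched substrate (k = 1.50 /M/s)
    initiator + stray impurity → spent initiator (k = 15.0 /M/s)

North ends longer because of the time: cut at 10 min, its length falls from 102 to 77.1. Living ends stand at 0.591% of the monomer charge at 10.0 min and 0.591% at 15.0 min in these two flasks, and the lengths have a ratio of 1.32 beside the stretch of 1.30; south-east and north exceed the forecast's lengths by factors of 1.84 and 1.79. Green's recipe, with a stretch of 1.42, goes from 101 at 10 min to 145 at 15 min, a ratio of 1.44.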